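**Retrosynthetic overview**
- Target ⇐ acetal hydrolysis ⇐ Negishi attachment of a purchased, pre-formed butenolide ring (as 3-bromofuran-2(5H)-one) to a C12 alkylzinc.
- Decalin ⇐ one redox-neutral, hydrogen-atom-initiated radical bicyclization of an acyclic triene that already carries C19 as CO2Me and C20 as a chiral acetal. Ring A forms first (C4–C5), then ring B (C10–C9), then H• is lost from C17: the H-in / cyclize / H-out sequence of copalyl diphosphate synthase.
- Triene ⇐ B-alkyl Suzuki coupling (C1–C10) of a (Z)-α-iodoenal with methyl 2-methylidenepent-4-enoate; enal ⇐ cross-metathesis; (E)-C8=C9 ⇐ zirconium-catalysed carboalumination of hex-1-en-5-yne.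
- Absolute configuration ⇐ threo-hydrobenzoin acetal at C20, which also protects the aldehyde and lets minor diastereomers be removed by chromatography.

Assumption: the SMILES is read as the normal-labdane enantiomer (4S,5R,9S,10S; 4β-CO2Me, 5α-H, 9α-H, 10β-CHO), and labdane numbering is used for positions (C4 bears Me/CO2Me, C10 the C20 carbon, C8 the C17 methylidene, C9 the C11–C12 chain, lactone C13–C16).

Step 1
Reactants: 1 hex-1-en-5-yne; 2 oxirane
Product: 5 (3E)-4-methylocta-3,7-dien-1-ol, via alkenylalane 3 (not isolated), via lithium alanate 4 (not isolated)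
Conditions: AlMe3, Cp2ZrCl2 (25 mol%), CH2Cl2, 0 °C to rt; evaporate; n-BuLi, hexane–THF, −30 °C; oxirane, to rt; aq. HCl
Reagents that add atoms: trimethylaluminium, C[Al](C)C
Why: Negishi zirconium-catalysed carboalumination adds Me and Al syn across the alkyne with Me on the internal carbon, and the derived alanate opens oxirane with retention at the alkenyl carbon, so the trisubstituted C8=C9 alkene is formed E (>98:2) while the terminal alkene is inert.

Step 2
Reactants: 5 (3E)-4-methylocta-3,7-dien-1-ol
Product: 6 (5E)-8-bromo-5-methylocta-1,5-diene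
Conditions: CBr4, PPh3, CH2Cl2, 0 °C
Reagents that add atoms: tetrabromomethane, BrC(Br)(Br)Br
Why: Appel bromination under neutral conditions converts the primary alcohol to the bromide without touching either alkene.

Step 3
Reactants: 6 (5E)-8-bromo-5-methylocta-1,5-diene; 7 (2E)-but-2-enal
Product: 8 (2E,6E)-9-bromo-6-methylnona-2,6-dienal
Conditions: 7 (4 equiv), second-generation Hoveyda–Grubbs catalyst RuCl2(H2IMes)(=CH-C6H4-2-O-i-Pr) (3 mol%), CH2Cl2, 40 °C
Reagents that add atoms: none
Why: Olefin cross-metathesis of the monosubstituted alkene with crotonaldehyde gives the (E)-enal with loss of propene, the trisubstituted alkene and the bromide being inert to the ruthenium carbene.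

Step 4
Reactants: 8 (2E,6E)-9-bromo-6-methylnona-2,6-dienal
Product: 9 (2Z,6E)-9-bromo-2-iodo-6-methylnona-2,6-dienal
Conditions: I2, K2CO3, DMAP (20 mol%), THF–H2O 1:1, rt
Reagents that add atoms: iodine, II
Why: Amine-catalysed α-iodination of an enal (Morita–Baylis–Hillman-type conjugate addition of DMAP, iodination of the enolate, elimination) gives the (Z)-2-iodoenal in which CHO stays trans to the chain.

Step 5
Reactants: 10 methyl 2-(bromomethyl)prop-2-enoate; 11 vinylmagnesium bromide
Product: 12 methyl 2-methylidenepent-4-enoate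
Conditions: CuI (10 mol%), THF, −78 to −40 °C
Reagents that add atoms: none
Why: Copper-catalysed SN2′ substitution of the allylic bromide by the vinyl Grignard reagent gives the skipped diene, the low temperature keeping the ester and the acrylate untouched.

Step 6
Reactants: 12 methyl 2-methylidenepent-4-enoate; 9 (2Z,6E)-9-bromo-2-iodo-6-methylnona-2,6-dienal
Product: 14 methyl (6E,10E)-13-bromo-6-formyl-10-methyl-2-methylidenetrideca-6,10-dienoate, via alkyl-9-BBN borane 13 (not isolated)
Conditions: 9-BBN, THF, 0 °C to rt; then 9, Pd(dppf)Cl2 (5 mol%), AsPh3 (10 mol%), Cs2CO3, DMF–THF–H2O, rt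
Reagents that add atoms: none
Why: 9-BBN hydroborates only the monosubstituted alkene (anti-Markovnikov, acrylate untouched) and the B-alkyl Suzuki–Miyaura coupling replaces iodine with retention, so the C1 chain ends cis to C6 (6E), the geometry the cyclization is designed around.

Step 7
Reactants: 14 methyl (6E,10E)-13-bromo-6-formyl-10-methyl-2-methylidenetrideca-6,10-dienoate; 15 threo-1,2-diphenylethane-1,2-diol (the enantiomer that delivers the 1S,4aS,5S,8aR decalin in step 8)
Product: 16 methyl (6E,10E)-13-bromo-6-(trans-4,5-diphenyl-1,3-dioxolan-2-yl)-10-methyl-2-methylidenetrideca-6,10-dienoate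
Conditions: PPTS (10 mol%), MgSO4, benzene, 60 °C
Reagents that add atoms: none
Why: Acid-catalysed acetalization with the C2-symmetric diol (no new stereocentre at the acetal carbon) keeps the E geometry, masks the aldehyde from cobalt hydride and installs the element that fixes the absolute configuration.

Step 8
Reactants: 16 methyl (6E,10E)-13-bromo-6-(trans-4,5-diphenyl-1,3-dioxolan-2-yl)-10-methyl-2-methylidenetrideca-6,10-dienoate
Product: 17 methyl (1S,4aS,5S,8aR)-5-(2-bromoethyl)-4a-(trans-4,5-diphenyl-1,3-dioxolan-2-yl)-1-methyl-6-methylidenedecahydronaphthalene-1-carboxylate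
Conditions: Co(salen)Cl (5 mol%; salen = (R,R)-N,N′-bis(3,5-di-tert-butylsalicylidene)cyclohexane-1,2-diaminate), PhSiH3 (10 mol%, two portions), degassed benzene (0.005 M), 25 to 40 °C; stop at full conversion; chromatography
Reagents that add atoms: none
Why: Proposed new method: a cobalt-hydride hydrogen-atom-transfer cycloisomerization in which Co–H (trivalent cobalt) gives H• to the methacrylate CH2 (the fastest acceptor, as in cobalt catalytic chain transfer of methacrylates), the tertiary C4 ester radical closes 6-endo onto C5 (ring A), the tertiary C10 radical closes 6-endo onto C9 (ring B), and divalent cobalt takes H• from the C17 methyl of the C8 radical to give the 8(17)-alkene and return Co–H (closest known reaction types: cobalt–salen/silane hydrogen-atom-transfer cycloisomerization of dienes and hydrogen-atom-transfer-initiated radical polyene bicyclization), with C4 and C5 set in a chair transition state that places the conjugated ester pseudo-equatorial and, because C1 is cis to C6 in 16, C6 pseudo-axial (CO2Me cis to C6, i.e. 4β-CO2Me/5α-H), C10 and C9 set in a second chair closure to the trans-decalin with the C11 chain equatorial, and the absolute sense set by the acetal, whose phenyl group leaning toward C1 blocks one alkene face, minor diastereomers being removed by chromatography.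

Step 9
Reactants: 18 furan-2(5H)-one
Product: 20 3-bromofuran-2(5H)-one, via trans-dibromolactone 19 (not isolated)
Conditions: Br2, CH2Cl2, 0 °C to rt; then Et3N, 0 °C
Reagents that add atoms: bromine, BrBr
Why: Anti addition of bromine followed by base-induced loss of HBr from the acidic α-position gives the α-bromobutenolide (bromination–dehydrobromination).

Step 10
Reactants: 17 methyl (1S,4aS,5S,8aR)-5-(2-bromoethyl)-4a-(trans-4,5-diphenyl-1,3-dioxolan-2-yl)-1-methyl-6-methylidenedecahydronaphthalene-1-carboxylate; 20 3-bromofuran-2(5H)-one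
Product: 22 methyl (1S,4aS,5S,8aR)-4a-(trans-4,5-diphenyl-1,3-dioxolan-2-yl)-1-methyl-6-methylidene-5-[2-(2-oxo-2,5-dihydrofuran-3-yl)ethyl]decahydronaphthalene-1-carboxylate, via alkylzinc bromide 21 (not isolated)
Conditions: Zn dust, LiCl, THF, 50 °C; then 20, Pd(dppf)Cl2 (5 mol%), THF, rt to 40 °C
Reagents that add atoms: none
Why: LiCl-promoted zinc insertion into the primary C–Br bond tolerates ester, acetal and alkene, and Negishi coupling with the α-bromobutenolide forms C12–C13 without touching any stereocentre; the butenolide is added only now because it would intercept the C8 radical of step 8.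

Step 11
Reactants: 22 methyl (1S,4aS,5S,8aR)-4a-(trans-4,5-diphenyl-1,3-dioxolan-2-yl)-1-methyl-6-methylidene-5-[2-(2-oxo-2,5-dihydrofuran-3-yl)ethyl]decahydronaphthalene-1-carboxylate
Product: 23 methyl (1S,4aS,5S,8aR)-4a-formyl-1-methyl-6-methylidene-5-[2-(2-oxo-2,5-dihydrofuran-3-yl)ethyl]decahydronaphthalene-1-carboxylate
Conditions: TFA–H2O–CH2Cl2 (1:1:10), 0 °C to rt
Reagents that add atoms: water, O
Why: Acid-catalysed acetal hydrolysis releases the C20 aldehyde and the recoverable diol; C10 is quaternary so nothing can epimerize, and the 8(17)-alkene tolerates the brief mild acid.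

**Compound list**
1 | hex-1-en-5-yne | C=CCCC#C | starting material
2 | oxirane | C1CO1 | starting material
3 | dimethyl[(1E)-2-methylhexa-1,5-dien-1-yl]alumane | C=CCC/C(C)=C/[Al](C)C | intermediate
4 | lithium butyl(dimethyl)[(1E)-2-methylhexa-1,5-dien-1-yl]aluminate | [Li+].CCCC[Al-](C)(C)/C=C(\C)CCC=C | intermediate
5 | (3E)-4-methylocta-3,7-dien-1-ol | C=CCC/C(C)=C/CCO | intermediate
6 | (5E)-8-bromo-5-methylocta-1,5-diene | C=CCC/C(C)=C/CCBr | intermediate
7 | (2E)-but-2-enal | C/C=C/C=O | starting material
8 | (2E,6E)-9-bromo-6-methylnona-2,6-dienal | O=C/C=C/CC/C(C)=C/CCBr | intermediate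
9 | (2Z,6E)-9-bromo-2-iodo-6-methylnona-2,6-dienal | O=C/C(I)=C/CC/C(C)=C/CCBr | intermediate
10 | methyl 2-(bromomethyl)prop-2-enoate | C=C(CBr)C(=O)OC | starting material
11 | vinylmagnesium bromide | C=C[Mg]Br | starting material
12 | methyl 2-methylidenepent-4-enoate | C=CCC(=C)C(=O)OC | intermediate
13 | methyl 5-(9-borabicyclo[3.3.1]nonan-9-yl)-2-methylidenepentanoate | C=C(CCCB1C2CCCC1CCC2)C(=O)OC | intermediate
14 | methyl (6E,10E)-13-bromo-6-formyl-10-methyl-2-methylidenetrideca-6,10-dienoate | C=C(C(=O)OC)CCC/C(C=O)=C\CC/C(C)=C/CCBr | intermediate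
15 | threo-1,2-diphenylethane-1,2-diol (one enantiomer; diol stereochemistry not shown here or in its acetals) | OC(c1ccccc1)C(O)c1ccccc1 | starting material
16 | methyl (6E,10E)-13-bromo-6-(trans-4,5-diphenyl-1,3-dioxolan-2-yl)-10-methyl-2-methylidenetrideca-6,10-dienoate | C=C(C(=O)OC)CCC/C(=C\CC/C(C)=C/CCBr)C1OC(c2ccccc2)C(c2ccccc2)O1 | intermediate
17 | methyl (1S,4aS,5S,8aR)-5-(2-bromoethyl)-4a-(trans-4,5-diphenyl-1,3-dioxolan-2-yl)-1-methyl-6-methylidenedecahydronaphthalene-1-carboxylate | C=C1CC[C@@H]2[C@](C3OC(c4ccccc4)C(c4ccccc4)O3)(CCC[C@]2(C)C(=O)OC)[C@H]1CCBr | intermediate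
18 | furan-2(5H)-one | O=C1OCC=C1 | starting material
19 | trans-3,4-dibromooxolan-2-one (racemic) | O=C1OC[C@H](Br)[C@H]1Br | intermediate
20 | 3-bromofuran-2(5H)-one | O=C1OCC=C1Br | intermediate
21 | alkylzinc bromide from 17 (C12–ZnBr) | C=C1CC[C@@H]2[C@](C3OC(c4ccccc4)C(c4ccccc4)O3)(CCC[C@]2(C)C(=O)OC)[C@H]1CC[Zn]Br | intermediate
22 | methyl (1S,4aS,5S,8aR)-4a-(trans-4,5-diphenyl-1,3-dioxolan-2-yl)-1-methyl-6-methylidene-5-[2-(2-oxo-2,5-dihydrofuran-3-yl)ethyl]decahydronaphthalene-1-carboxylate | C=C1CC[C@@H]2[C@](C3OC(c4ccccc4)C(c4ccccc4)O3)(CCC[C@]2(C)C(=O)OC)[C@H]1CCC1=CCOC1=O | intermediate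
23 | methyl (1S,4aS,5S,8aR)-4a-formyl-1-methyl-6-methylidene-5-[2-(2-oxo-2,5-dihydrofuran-3-yl)ethyl]decahydronaphthalene-1-carboxylate | C=C1CC[C@@H]2[C@](C=O)(CCC[C@]2(C)C(=O)OC)[C@H]1CCC1=CCOC1=O | target

**Step count**
Total: 11 steps (steps 5 and 9 make the two small coupling partners).
Longest linear sequence: 9 steps (1, 2, 3, 4, 6, 7, 8, 10, 11).

**Three steps most likely to fail**

Step 8 (bicyclization). This step is unprecedented in this form. The risks are capture of the ring A radical before the second closure, isomerization of the product alkene, the C4 epimer if the ester prefers the pseudo-axial site, and low facial bias from the acetal (both hydrobenzoin enantiomers are available). The fallback sets out from 9 and comes back at 17, replacing the hydrogen-atom manifold by the precedented oxidative cyclization of a β-keto ester and setting C4 by alkylation. Negishi coupling of 9 with commercial (3-ethoxy-3-oxopropyl)zinc bromide (Pd(dppf)Cl2) gives ethyl (4E,8E)-11-bromo-4-formyl-8-methylundeca-4,8-dienoate F1. Acetalization with 15 (whichever enantiomer leads to the drawn decalin F5) as in step 7 gives ethyl (4E,8E)-11-bromo-4-(trans-4,5-diphenyl-1,3-dioxolan-2-yl)-8-methylundeca-4,8-dienoate F2. Crossed Claisen condensation with lithium 1-methoxyethen-1-olate F3 (from methyl acetate and LiN(i-Pr)2, THF, −78 °C) gives methyl (6E,10E)-13-bromo-6-(trans-4,5-diphenyl-1,3-dioxolan-2-yl)-10-methyl-3-oxotrideca-6,10-dienoate F4. Mn(OAc)3/Cu(OAc)2 in EtOH–AcOH (trivalent manganese makes the β-keto ester radical, Cu(OAc)2 turns the C8 radical into the 8(17)-alkene) gives the 3-oxo-4-demethyl analogue of 17 F5. C-Methylation (K2CO3, MeI, acetone) from the α face, anti to the axial C20 group, gives the 3-oxo analogue of 17 F6 with the 4β-ester. Its C3 tosylhydrazone F7 (TsNHNH2) is reduced with catecholborane then NaOAc to give 17.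

Step 10 (late Negishi coupling). Zinc insertion may be slow in this hindered molecule and the bromobutenolide is base- and nucleophile-sensitive. The fallback sets out from 17 and comes back at 22, building the butenolide unsaturation after the C–C bond. 3-Bromooxolan-2-one with PhSH/Et3N gives 3-(phenylsulfanyl)oxolan-2-one F8. Its lithium enolate F9 (LiN(SiMe3)2, THF–DMPU, −78 °C) is alkylated by 17 (NaI) to give the α-phenylsulfanyl lactone F10 (C13 epimers). NaIO4 gives the sulfoxide F11, and thermal syn-elimination (toluene, 110 °C, CaCO3) gives the endocyclic butenolide 22.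

Step 11 (hydrolysis of a hindered, neopentyl diaryl-dioxolane next to an acid-labile exocyclic alkene). The fallback sets out from 22 and comes back at 23, avoiding protic hydrolysis. Exchange with ethane-1,2-dithiol and BF3·OEt2 (CH2Cl2, −30 °C) gives the 1,3-dithiolane F12, which is unmasked by alkylative hydrolysis (MeI, CaCO3, aqueous MeCN, 45 °C) under near-neutral conditions.

**Further compounds**
F1 | step 8 | ethyl (4E,8E)-11-bromo-4-formyl-8-methylundeca-4,8-dienoate | CCOC(=O)CC/C(C=O)=C\CC/C(C)=C/CCBr
F2 | step 8 | ethyl (4E,8E)-11-bromo-4-(trans-4,5-diphenyl-1,3-dioxolan-2-yl)-8-methylundeca-4,8-dienoate | CCOC(=O)CC/C(=C\CC/C(C)=C/CCBr)C1OC(c2ccccc2)C(c2ccccc2)O1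
F3 | step 8 | lithium 1-methoxyethen-1-olate | [Li+].[O-]C(=C)OC
F4 | step 8 | methyl (6E,10E)-13-bromo-6-(trans-4,5-diphenyl-1,3-dioxolan-2-yl)-10-methyl-3-oxotrideca-6,10-dienoate | COC(=O)CC(=O)CC/C(=C\CC/C(C)=C/CCBr)C1OC(c2ccccc2)C(c2ccccc2)O1
F5 | step 8 | 3-oxo-4-demethyl analogue of 17 (C4 epimers) | C=C1CC[C@@H]2[C@](C3OC(c4ccccc4)C(c4ccccc4)O3)(CCC(=O)C2C(=O)OC)[C@H]1CCBr
F6 | step 8 | 3-oxo analogue of 17 (4β-CO2Me, 4α-Me) | C=C1CC[C@@H]2[C@](C3OC(c4ccccc4)C(c4ccccc4)O3)(CCC(=O)[C@]2(C)C(=O)OC)[C@H]1CCBr
F7 | step 8 | C3 tosylhydrazone of F6 | C=C1CC[C@@H]2[C@](C3OC(c4ccccc4)C(c4ccccc4)O3)(CCC(=NNS(=O)(=O)c5ccc(C)cc5)[C@]2(C)C(=O)OC)[C@H]1CCBr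
F8 | step 10 | 3-(phenylsulfanyl)oxolan-2-one (racemic) | O=C1OCCC1Sc1ccccc1
F9 | step 10 | lithium enolate of F8 | [Li+].[O-]C1=C(Sc2ccccc2)CCO1
F10 | step 10 | α-phenylsulfanyl lactone from 17 and F9 (C13 epimers) | C=C1CC[C@@H]2[C@](C3OC(c4ccccc4)C(c4ccccc4)O3)(CCC[C@]2(C)C(=O)OC)[C@H]1CCC1(Sc3ccccc3)CCOC1=O
F11 | step 10 | sulfoxide of F10 | C=C1CC[C@@H]2[C@](C3OC(c4ccccc4)C(c4ccccc4)O3)(CCC[C@]2(C)C(=O)OC)[C@H]1CCC1(S(=O)c3ccccc3)CCOC1=O
F12 | step 11 | 1,3-dithiolane analogue of 22 at C20 | C=C1CC[C@@H]2[C@](C3SCCS3)(CCC[C@]2(C)C(=O)OC)[C@H]1CCC1=CCOC1=O
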